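**Plan**

- Retrosynthesis: ring B is first taken back to its 4,5-dihydro level, C7–Br to a C7 ketone, and C2–Br and C3–Br to C–H. The C7–C7a bond is then cut (ring B opened to a butanoic acid), and finally the C3a–C4 bond (acyl group on a pyrrole β carbon).
- Forward: ring A (the pyrrole) is bought. A four-carbon chain from succinic anhydride is attached at its β carbon, and ring B is closed onto the neighbouring α carbon as a cyclic ketone. Ring A is then brominated twice, the ketone becomes the C7 bromoalkene, and ring B is dehydrogenated last.
- Enabling feature: C7 is bonded to the pyrrole α carbon C7a, so ring B can be closed by acylating that α carbon from a chain held on C3a. The resulting 7-oxo-tetrahydroindole has only C2 and C3 left as ring C–H positions, and its carbonyl carbon is the later C7–Br.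
- No benzene ring is ever brominated, so the regiochemistry of all three bromines follows from the skeleton.
- Stereochemistry: the target is achiral and no stereocenter arises at any stage.

Key step: step 3

Remark: indole numbering (N1, C2, C3, C3a, C4 to C7, C7a) is used for every bicyclic compound, also before aromatisation; ring A is the pyrrole ring, ring B the carbocycle.

**Route**

Step 1
Reactants: 1 1-(phenylsulfonyl)-1H-pyrrole; 2 succinic anhydride
Product: 3 4-oxo-4-[1-(phenylsulfonyl)-1H-pyrrol-3-yl]butanoic acid
Conditions: AlCl3 (2.5 equiv), ClCH2CH2Cl, 0 °C to rt; then ice/aq. HCl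
Reagents that add atoms: none
Why: Friedel–Crafts acylation, for which AlCl3 is known to direct N-sulfonylpyrroles to the β carbon C3; the anhydride opens to give the keto acid directly.

Step 2
Reactants: 3 4-oxo-4-[1-(phenylsulfonyl)-1H-pyrrol-3-yl]butanoic acid
Product: 4 4-[1-(phenylsulfonyl)-1H-pyrrol-3-yl]butanoic acid
Conditions: Zn(Hg), conc. HCl, toluene/H2O, reflux
Reagents that add atoms: none
Why: Clemmensen reduction of the aryl ketone, as in the classical Haworth sequence for β-aroylpropionic acids; the N-sulfonyl group protects the pyrrole from acid-induced oligomerisation and the carboxylic acid is not reduced.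

Step 3
Reactants: 4 4-[1-(phenylsulfonyl)-1H-pyrrol-3-yl]butanoic acid
Product: 6 1-(phenylsulfonyl)-1,4,5,6-tetrahydro-7H-indol-7-one, via 4-[1-(phenylsulfonyl)pyrrol-3-yl]butanoic trifluoroacetic anhydride 5 (not isolated)
Conditions: TFAA (2 equiv), CH2Cl2, 0 °C to rt
Reagents that add atoms: none
Why: TFAA converts the acid into mixed anhydride 5, whose alkanoyl carbonyl is attacked by pyrrole carbon C2 next to the side chain, and loss of the proton from the σ-complex restores the pyrrole and gives the aryl ketone. This is an intramolecular Friedel–Crafts acylation, the ring-closing half of a Haworth-type annulation, and the same closure is known for 4-(1-arylsulfonylpyrrol-3-yl)butanoic acids. Ring B closes in a 6-exo-trig mode at the acyl carbon, the pyrrole C2–C3 bond becoming the ring fusion, and the new bond is the future C7–C7a bond. No stereocenter is created. The step needs attack at the α carbon C2 and not at the β carbon C4 on the other side of the chain: α attack gives the better stabilised σ-complex, the 3-alkyl group activates C2 as its ortho position, and the absence of AlCl3 avoids the conditions that steer N-sulfonylpyrroles to β substitution. The ketone formed deactivates the ring, so a second acylation is not expected.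

Step 4
Reactants: 6 1-(phenylsulfonyl)-1,4,5,6-tetrahydro-7H-indol-7-one
Product: 7 1,4,5,6-tetrahydro-7H-indol-7-one
Conditions: NaOH (2 M aq.), 1,4-dioxane, rt
Reagents that add atoms: none
Why: N-desulfonylation by attack of hydroxide at sulfur, which is mild for a 2-acyl-N-sulfonylpyrrole because the 2-acylpyrrolide is a stabilised leaving group; it frees the N–H pyrrole needed for fast ring bromination.

Step 5
Reactants: 7 1,4,5,6-tetrahydro-7H-indol-7-one
Product: 9 2,3-dibromo-1,4,5,6-tetrahydro-7H-indol-7-one, via 3-bromo-1,4,5,6-tetrahydro-7H-indol-7-one 8 (not isolated)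
Conditions: NBS (2.05 equiv), THF, −78 °C to rt, dark
Reagents that add atoms: N-bromosuccinimide, O=C1CCC(=O)N1Br
Why: Electrophilic aromatic bromination: a 2-acylpyrrole is substituted at its 4- and 5-positions, here C3 and C2 and the only ring C–H positions, so two equivalents of NBS at low temperature in the dark should give the dibromide before slower bromination at C6 (α to the ketone) or at C4 can start.

Step 6
Reactants: 9 2,3-dibromo-1,4,5,6-tetrahydro-7H-indol-7-one
Product: 10 2,3,7-tribromo-4,5-dihydro-1H-indole
Conditions: P(OPh)3, Br2, CH2Cl2, −60 °C; then Et3N and 9, −60 °C to rt, then reflux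
Reagents that add atoms: bromine, BrBr
Why: Deoxybromination of an enolisable ketone with the bromophosphonium bromide that bromine and P(OPh)3 form in the flask at −60 °C: the carbonyl oxygen, electron-rich as part of a vinylogous amide, attacks phosphorus, bromide adds to C7, triphenyl phosphate leaves with help from the pyrrole nitrogen and Et3N removes a C6 proton to give the C6=C7 bromoalkene; the product is kept basic and taken on at once, since protonation at C6 would lead back to the ketone.

Step 7
Reactants: 10 2,3,7-tribromo-4,5-dihydro-1H-indole
Product: 11 2,3,7-tribromo-1H-indole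
Conditions: DDQ (1.2 equiv), toluene, rt to 60 °C
Reagents that add atoms: none
Why: DDQ dehydrogenation: hydride abstraction from allylic C5 (cation stabilised through C6=C7 and the pyrrole nitrogen) and proton loss from C4 complete the benzene ring, a strongly favoured aromatisation of a dihydroindole that leaves the three C–Br bonds untouched.

**Compound list**

1 | 1-(phenylsulfonyl)-1H-pyrrole | O=S(=O)(c1ccccc1)n1cccc1 | starting material
2 | succinic anhydride | O=C1CCC(=O)O1 | starting material
3 | 4-oxo-4-[1-(phenylsulfonyl)-1H-pyrrol-3-yl]butanoic acid | OC(=O)CCC(=O)c1ccn(c1)S(=O)(=O)c1ccccc1 | intermediate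
4 | 4-[1-(phenylsulfonyl)-1H-pyrrol-3-yl]butanoic acid | OC(=O)CCCc1ccn(c1)S(=O)(=O)c1ccccc1 | intermediate
5 | 4-[1-(phenylsulfonyl)pyrrol-3-yl]butanoic trifluoroacetic anhydride | O=C(CCCc1ccn(c1)S(=O)(=O)c1ccccc1)OC(=O)C(F)(F)F | intermediate
6 | 1-(phenylsulfonyl)-1,4,5,6-tetrahydro-7H-indol-7-one | O=C1CCCc2ccn(c12)S(=O)(=O)c1ccccc1 | intermediate
7 | 1,4,5,6-tetrahydro-7H-indol-7-one | O=C1CCCc2cc[nH]c12 | intermediate
8 | 3-bromo-1,4,5,6-tetrahydro-7H-indol-7-one | O=C1CCCc2c1[nH]cc2Br | intermediate
9 | 2,3-dibromo-1,4,5,6-tetrahydro-7H-indol-7-one | O=C1CCCc2c1[nH]c(Br)c2Br | intermediate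
10 | 2,3,7-tribromo-4,5-dihydro-1H-indole | BrC1=CCCc2c1[nH]c(Br)c2Br | intermediate
11 | 2,3,7-tribromo-1H-indole | Brc1[nH]c2c(Br)cccc2c1Br | target

**Count**

Total steps: 7. Longest linear sequence: 7 steps (1 to 11).

**Steps most likely to fail**

Step 6. The ketone is a vinylogous amide, so activation at oxygen may stall. The free N–H may also be phosphorylated and consume reagent. The bromoalkene may revert to the ketone through protonation at C6 and hydrolysis during work-up. The fallback sets out from 9: condensation with hydrazine hydrate in ethanol should give 2,3-dibromo-1,4,5,6-tetrahydro-7H-indol-7-one hydrazone F1. Oxidation of F1 with NBS in pyridine at 0 °C is a Barton-type vinyl halide synthesis: a diazo compound forms, is brominated at carbon, loses N2 and then the C6 proton. This makes the bromoalkene under basic conditions and comes back to the route at 10.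

Step 7. The electron-rich N–H bromovinylpyrrole may be over-oxidised or oligomerise with DDQ, and the acidic hydroquinone formed may promote hydrolysis back to the ketone. The fallback sets out from 10: N-acylation with Boc2O, DMAP and Et3N in MeCN should give tert-butyl 2,3,7-tribromo-4,5-dihydro-1H-indole-1-carboxylate F2. The carbamate makes the ring less electron-rich and the bromoalkene no longer acid-labile. DDQ in refluxing toluene then dehydrogenates it to tert-butyl 2,3,7-tribromo-1H-indole-1-carboxylate F3, and K2CO3 in MeOH at rt removes the carbamate, coming back to the route at 11.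

Step 3. Ring closure may go in part to the β carbon C4, giving the isoindolone skeleton, or the mixed anhydride may acylate a second molecule instead of its own ring. The fallback sets out from 4: NaOH in aqueous dioxane at reflux removes the sulfonyl group to give 4-(1H-pyrrol-3-yl)butanoic acid F4. Coupling with dimethylamine hydrochloride (EDC·HCl, HOBt, iPr2NEt, CH2Cl2) gives N,N-dimethyl-4-(1H-pyrrol-3-yl)butanamide F5. POCl3 in ClCH2CH2Cl at high dilution then forms the same C7–C7a bond by an intramolecular Vilsmeier–Haack acylation; a free N–H pyrrole has a much stronger α preference. This gives N,N-dimethyl-1,4,5,6-tetrahydro-7H-indol-7-iminium chloride F6, which aqueous NaOAc hydrolyses to the ketone. The route is rejoined at 7, and step 4 is then not needed.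

**Further compounds**

F1 | step 6 | 2,3-dibromo-1,4,5,6-tetrahydro-7H-indol-7-one hydrazone | NN=C1CCCc2c1[nH]c(Br)c2Br
F2 | step 7 | tert-butyl 2,3,7-tribromo-4,5-dihydro-1H-indole-1-carboxylate | CC(C)(C)OC(=O)n1c(Br)c(Br)c2CCC=C(Br)c12
F3 | step 7 | tert-butyl 2,3,7-tribromo-1H-indole-1-carboxylate | CC(C)(C)OC(=O)n1c(Br)c(Br)c2cccc(Br)c12
F4 | step 3 | 4-(1H-pyrrol-3-yl)butanoic acid | OC(=O)CCCc1cc[nH]c1
F5 | step 3 | N,N-dimethyl-4-(1H-pyrrol-3-yl)butanamide | CN(C)C(=O)CCCc1cc[nH]c1
F6 | step 3 | N,N-dimethyl-1,4,5,6-tetrahydro-7H-indol-7-iminium chloride | C[N+](C)=C1CCCc2cc[nH]c12.[Cl-]
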